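- At 3.00 h of the winter run G reads 0% and J 18.3%, so a leftover of 81.7% of the charge stands in forms I do not read.

| flask | G | E | remark | time |
|---|---|---|---|---|
| winter | 0.050 M | 0.025 M | run made earlier |  |
| midnight | 0.025 M | 0.025 M | run made earlier |  |
| Thursday's | 0.050 M | 0.0250 M | a closed flask charged with all of it at once and left for 5.0 h | 5.0 h |
| Monday's | 0.050 M (fed, over 2.50 h) | 0.0250 M | a stirred flask in which G is dosed at a steady rate over 2.50 h without added volume, worked up at 5.0 h | 5.0 h |
| Tuesday's | 0.050 M | 0.0250 M | a single well-mixed tank run continuously and read at steady state, 5.0 h in it on average |  |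

winter run (percent of the G charged)

| time / h | J / % | G / % |
|---|---|---|
| 0.250 | 0 | 60.1 |
| 0.417 | 1.0 | 42.8 |
| 0.833 | 2.3 | 18.9 |
| 1.50 | 7.6 | 4.8 |
| 3.00 | 18.3 | 0 |

midnight run (percent of the G charged)

| time / min | J / % | G / % |
|---|---|---|
| 5.00 | 0.1 | 83.8 |
| 10.0 | 0.1 | 69.8 |
| 15.0 | 0 | 58.8 |
| 30.0 | 1.1 | 35.4 |
| 60.0 | 3.7 | 13.3 |

(readings scatter by 0.5 percentage points)

- order of the set-ups by the amount of J at the outlet or at the end, in percent of the G put in, highest first (Thursday's / Monday's / Tuesday's)
- amount of J at the outlet or at the end, in percent of the G put in, Thursday's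
- amount of J at the outlet or at the end, in percent of the G put in, Monday's
- amount of J at the outlet or at the end, in percent of the G put in, Tuesday's

- the stated concentrations are those of everything mixed, before any reaction; amounts are the same in each set-up
- the feed brings no volume worth counting
- the earlier runs were made in a closed, stirred flask

- Two times carry my reckoning. G's lifetime, from the fraction 13.3% left at 60.0 min of the midnight run, is 0.496 h.
- The slow time, the mean wait for J if I count the whole leftover as bound for J, is 12.4 h, read from the winter J after subtracting G's lifetime.
- The slow time is far longer than G's lifetime, by a ratio of 25.0, so in my reckoning J follows G as one first-order wait.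
- A set-up then acts through its delay. The fraction not yet J falls as exp(−(t − delay)/slow time), the delay being G's lifetime, plus half the dosing time when G is fed. In the tank, each time enters as mean stay/(mean stay + time), and the two factors multiply.
- My reckoning gives Thursday's 30.5%, Monday's 23.1% and Tuesday's 26.2%.
- The forecast gives 30%, 23% and 26%, in the order Thursday's > Tuesday's > Monday's, on the ground that “J appears only after a lag”.
- The flasks give 30.9%, 23.3% and 26.1%, in the order Thursday's > Tuesday's > Monday's.

    G → D (k = 0.0240 min⁻¹)
    D ⇌ L (K = 0.520, k = 0.00230 min⁻¹)
    L → Q (k = 0.00290 min⁻¹)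
    L → J (k = 0.100 min⁻¹)
    G + E → X (k = 0.490 M⁻¹ min⁻¹)

- Thursday's stands at 30.9% through the time allowed and the step from G + E to X acting together. Left for 50.0 h, Thursday's gives 71.4%, and with that step taken away, Thursday's gives 40.8% at 5.0 h.
- At 20 h in Thursday's flask, the slow time gives 79.3%, but the computed reading is 65.9%. X holds 26.4% there, and I had counted that as bound for J.

The numbers in the tables were computed from invented constants, noise included.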